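**Retrosynthetic overview**

1. Locants used below: ring A C1 (CMe2), C2 (CHOH), C3 (CH2), C4 (=CH), C5 (=CMe), C6 (CH); chain C7–C11 (C11 = CHOH); ring B C12 (epoxide C), C13 (epoxide CH), C14 (CHOH), C15 (C–CH2OH), C16 (=CH), C17 (CHOH).
2. Target ⇐ global desilylation ⇐ Negishi coupling at C8–C9 of the (E)-alkenylzirconocene from ring-A alkyne 20 with (Z)-iodide 32, which carries all of ring B.
3. 20 ⇐ allylic-diazene transposition (C4 carbinol → C6–H and C4=C5) ⇐ 1,3-syn reduction (C2) and CBS reduction (C4) ⇐ enone 12 ⇐ strain-release formal [4+2] of cyclobutenone 8 with 1,1-diethoxyethene 9, which forms C3–C4 and C1–C2 in one operation.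
4. Enabling feature: in ring A the gem-dimethyl carbon C1, C6, methyl-bearing C5 and sp2 C4 are contiguous, and C1 and C4 are bridged by the CH(OH)–CH2 pair C2–C3. C4–C5–C6–C1 is therefore the carbon set of a 2,4,4-trimethylcyclobut-2-enone (C4 = carbonyl carbon, opened to a vinylketene), and C2–C3 is a masked acetate (ketene acetal).
5. 32 ⇐ silylation ⇐ double carbonyl reduction ⇐ C11-alkoxide-directed epoxidation of planar quinone 29 ⇐ purchased arene 21. Ring order: cyclobutenone (step 1) → ring A (step 3); ring B is the purchased benzene ring, dearomatised in step 14, with the epoxide ring closed in step 15.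

Key step: step 3

Remark on the chemistry: the CBS reductions (steps 4 and 12) are assigned with the usual model, taking the α-methylated alkenyl carbon (step 4) and the aryl group (step 12) as the large substituent. Compounds 1, 2, 5, 9 and 21 and all reagents are taken as purchasable.

**Route**

Step 1
Reactants: 1 isobutyryl chloride; 2 1-ethoxyprop-1-yne
Product: 4 3-ethoxy-2,4,4-trimethylcyclobut-2-en-1-one, via dimethylketene 3 (not isolated)
Conditions: Et3N, MeCN, 70 °C
Reagents that add atoms: none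
Why: Triethylamine dehydrochlorinates 1 to dimethylketene, which undergoes the known ketene–alkoxyalkyne [2+2] cycloaddition with the ketene carbonyl carbon bonding to the methyl-bearing (nucleophilic) alkyne carbon, so the CMe2 carbon ends up next to C–OEt.

Step 2
Reactants: 4 3-ethoxy-2,4,4-trimethylcyclobut-2-en-1-one; 5 ethynyl(trimethyl)silane
Product: 8 2,4,4-trimethyl-3-[(trimethylsilyl)ethynyl]cyclobut-2-en-1-one, via lithium (trimethylsilyl)acetylide 6 (not isolated), via 1,2-adduct 7 (not isolated)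
Conditions: 5, n-BuLi, THF, −78 °C; then 4, −78 → 0 °C; then 1 M HCl, 0 °C
Reagents that add atoms: water, O
Why: 1,2-Addition of the acetylide to the vinylogous ester carbonyl, then acid hydrolysis of the enol ether and loss of water (Stork–Danheiser-type transposition, standard for 3-alkoxycyclobutenones), moves the carbonyl to the former C–OEt carbon and puts the alkynyl group on the β-carbon.

Step 3
Reactants: 8 2,4,4-trimethyl-3-[(trimethylsilyl)ethynyl]cyclobut-2-en-1-one; 9 1,1-diethoxyethene
Product: 12 5,5-diethoxy-2,4,4-trimethyl-3-[(trimethylsilyl)ethynyl]cyclohex-2-en-1-one, via vinylketene 10 (not isolated), via cyclobutanone adduct 11 (not isolated)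
Conditions: 9 (3 equiv), PhMe, 110 °C, sealed tube (base-washed glass)
Reagents that add atoms: none
Why: Proposed new method: thermal conrotatory 4π-electrocyclic opening of the strained cyclobutenone (cleavage of C4–C1) gives vinylketene 10, whose electrophilic ketene carbon C4 is attacked by the nucleophilic CH2 terminus (C3) of the ketene acetal to give a dienolate/dialkoxycarbenium zwitterion; collapse at the α-carbon C5 gives the donor–acceptor cyclobutanone 11 reversibly, whereas collapse at the γ-carbon C1 onto C2 gives the strain-free conjugated cyclohexenone 12 irreversibly, so both C3–C4 and C1–C2 form in the one operation. The closest known reaction types are the ketene–ketene acetal [2+2] cycloaddition, the Danheiser benzannulation (cyclobutenone → vinylketene trapped by an electron-rich two-carbon partner), the Lewis-acid opening of 3-alkoxycyclobutanones to 1,4-zwitterions that close in a formal [4+2] sense, and the acid-promoted 2-vinylcyclobutanone → cyclohexenone ring expansion. Ring A is the only ring closed, in a stepwise polar [4+2] mode (C4–C5–C6–C1 from the vinylketene, C3–C2 from the acetal), the second bond arising by six-membered intramolecular vinylogous Mukaiyama-aldol-type closure. No stereocenter is created: 12 is achiral and the stereocenter of 11 is erased on ring expansion, so absolute configuration is introduced afterwards by reagent control. The selectivities needed are the orientation of the first bond (secured by polarity: acetal CH2 to ketene carbonyl carbon), γ- over α-closure (secured by reversibility of the push–pull cyclobutanone and about 25 kcal/mol of ring strain), and trapping faster than the 1,5-hydrogen shift of the vinylketene or loss of ethanol from the β-keto ketal (excess acetal, neutral conditions, no Lewis acid).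

Step 4
Reactants: 12 5,5-diethoxy-2,4,4-trimethyl-3-[(trimethylsilyl)ethynyl]cyclohex-2-en-1-one
Product: 14 (5S)-5-hydroxy-2,2,4-trimethyl-3-[(trimethylsilyl)ethynyl]cyclohex-3-en-1-one, via ketal alcohol 13 (not isolated)
Conditions: (R)-Me-CBS (20 mol %), catecholborane, PhMe, −78 °C; then aq. oxalic acid, THF, 0 → 25 °C
Reagents that add atoms: water, O
Why: Corey–Bakshi–Shibata 1,2-reduction with C5 (α-methylated alkenyl carbon) as the large and the C3 methylene as the small substituent should give the (S)-carbinol at C4 with the (R)-catalyst, and the mild acidic work-up hydrolyses the strained diethyl ketal without ionising the allylic alcohol.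

Step 5
Reactants: 14 (5S)-5-hydroxy-2,2,4-trimethyl-3-[(trimethylsilyl)ethynyl]cyclohex-3-en-1-one
Product: 16 (1R,3S)-5-ethynyl-4,6,6-trimethylcyclohex-4-ene-1,3-diol, via silylated diol 15 (not isolated)
Conditions: Et2BOMe, NaBH4, THF/MeOH (4:1), −78 °C; then K2CO3, MeOH, 25 °C
Reagents that add atoms: none
Why: Narasaka–Prasad reduction: the diethylboron chelate between the C4 alkoxide and the C2 carbonyl is attacked by external hydride on the face away from the boron bridge, which should give the 1,3-syn (cis) diol and so the (R)-carbinol at C2, and K2CO3 in methanol then cleaves the boronate and the alkyne C–Si bond.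

Step 6
Reactants: 16 (1R,3S)-5-ethynyl-4,6,6-trimethylcyclohex-4-ene-1,3-diol
Product: 19 (1R,5S)-5-ethynyl-4,6,6-trimethylcyclohex-3-en-1-ol, via sulfonylhydrazine 17 (not isolated), via allylic diazene 18 (not isolated)
Conditions: 2-O2NC6H4SO2NHNH2, PPh3, DEAD, THF, −30 → 25 °C
Reagents that add atoms: none
Why: Myers reductive transposition: Mitsunobu displacement of the allylic C4 hydroxyl (the neopentyl C2 hydroxyl is inert) occurs with inversion, loss of sulfinic acid gives the monoalkyl diazene, and its retro-ene loss of N2 delivers hydrogen to C6 on the face of nitrogen, which sets C6 as (S) (side chain cis to the C2 hydroxyl) and moves the double bond to C4=C5.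

Step 7
Reactants: 19 (1R,5S)-5-ethynyl-4,6,6-trimethylcyclohex-3-en-1-ol
Product: 20 triethyl{[(1R,5S)-5-ethynyl-4,6,6-trimethylcyclohex-3-en-1-yl]oxy}silane
Conditions: Et3SiOTf, 2,6-lutidine, CH2Cl2, −78 °C
Reagents that add atoms: triethylsilyl trifluoromethanesulfonate, CC[Si](CC)(CC)OS(=O)(=O)C(F)(F)F
Why: Silyl triflate silylation of the hindered secondary alcohol, needed because the next organometallic step does not tolerate a free hydroxyl; no stereocenter is touched.

Step 8
Reactants: 21 4-bromo-2,5-dimethoxybenzaldehyde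
Product: 22 4-(hydroxymethyl)-2,5-dimethoxybenzaldehyde
Conditions: Bu3SnCH2OH, Pd(PPh3)4 (5 mol %), 1,4-dioxane, 90 °C
Reagents that add atoms: (tributylstannyl)methanol, CCCC[Sn](CCCC)(CCCC)CO
Why: Kosugi–Migita–Stille coupling of the aryl bromide (activated by the para formyl group) with the hydroxymethylstannane installs the future C15 hydroxymethyl group.

Step 9
Reactants: 22 4-(hydroxymethyl)-2,5-dimethoxybenzaldehyde
Product: 23 4-({[tert-butyl(diphenyl)silyl]oxy}methyl)-2,5-dimethoxybenzaldehyde
Conditions: t-BuPh2SiCl, imidazole, DMF, 0 → 25 °C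
Reagents that add atoms: tert-butyl(chloro)diphenylsilane, CC(C)(C)[Si](Cl)(c1ccccc1)c1ccccc1
Why: Standard silylation of the primary alcohol with a group that survives the hydride, cerium and base steps that follow.

Step 10
Reactants: 23 4-({[tert-butyl(diphenyl)silyl]oxy}methyl)-2,5-dimethoxybenzaldehyde
Product: 24 1-[4-({[tert-butyl(diphenyl)silyl]oxy}methyl)-2,5-dimethoxyphenyl]but-2-yn-1-ol (racemic)
Conditions: MeC≡CMgBr, THF, −78 → 0 °C; aq. NH4Cl
Reagents that add atoms: 1-propynylmagnesium bromide, CC#C[Mg]Br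
Why: Grignard addition to the aldehyde brings in C10, C9 and the C9 methyl group; the C11 configuration is set two steps later.

Step 11
Reactants: 24 racemic propargylic alcohol
Product: 25 1-[4-({[tert-butyl(diphenyl)silyl]oxy}methyl)-2,5-dimethoxyphenyl]but-2-yn-1-one
Conditions: MnO2, CH2Cl2, 25 °C
Reagents that add atoms: none
Why: MnO2 oxidises the benzylic, propargylic alcohol selectively to the ynone; the ortho substituent is a methyl ether, so the ynone cannot cyclise.

Step 12
Reactants: 25 aryl ynone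
Product: 26 (1S)-1-[4-({[tert-butyl(diphenyl)silyl]oxy}methyl)-2,5-dimethoxyphenyl]but-2-yn-1-ol
Conditions: (R)-Me-CBS (1.0 equiv), catecholborane, PhMe, −78 °C
Reagents that add atoms: none
Why: Corey–Bakshi–Shibata reduction of the ynone with the ortho-substituted aryl group as the large and the linear propynyl group as the small substituent should give the (S)-carbinol, which is C11 of the target.

Step 13
Reactants: 26 (S)-propargylic alcohol
Product: 28 (1S,2Z)-1-[4-({[tert-butyl(diphenyl)silyl]oxy}methyl)-2,5-dimethoxyphenyl]-3-iodobut-2-en-1-ol, via alkenylalanate 27 (not isolated)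
Conditions: NaAlH2(OCH2CH2OMe)2, THF, 0 → 25 °C; then I2, −78 °C
Reagents that add atoms: iodine, [I][I]
Why: The aluminium alkoxide delivers hydride to the proximal alkyne carbon (trans-hydroalumination) and iodinolysis of the cyclic alkenylalanate with retention gives the (Z)-iodide with iodine cis to the carbinol carbon, which is the C9=C10 geometry of the target.

Step 14
Reactants: 28 (Z)-iodo allylic alcohol
Product: 29 2-({[tert-butyl(diphenyl)silyl]oxy}methyl)-5-[(1S,2Z)-1-hydroxy-3-iodobut-2-en-1-yl]cyclohexa-2,5-diene-1,4-dione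
Conditions: (NH4)2Ce(NO3)6, MeCN/H2O (2:1), 0 °C
Reagents that add atoms: water, O
Why: Oxidative demethylation of the para-dimethoxyarene by tetravalent cerium gives the para-quinone, a planar ring whose only stereochemical information is C11.

Step 15
Reactants: 29 hydroxyalkyl quinone
Product: 30 (1S,6R)-4-({[tert-butyl(diphenyl)silyl]oxy}methyl)-1-[(1S,2Z)-1-hydroxy-3-iodobut-2-en-1-yl]-7-oxabicyclo[4.1.0]hept-3-ene-2,5-dione
Conditions: t-BuOOH, n-BuLi, THF, −78 → −40 °C; aq. NH4Cl
Reagents that add atoms: tert-butyl hydroperoxide, CC(C)(C)OO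
Why: Alkoxide-directed Weitz–Scheffer epoxidation: the C11 lithium alkoxide delivers tert-butyl peroxide to C13 of its own double bond, and allylic 1,2-strain (C11–H eclipsing the ring C12–C17 bond, iodoalkenyl arm on the far face) should place the epoxide oxygen on the face that gives the C11/C12/C13 relationship of the target.

Step 16
Reactants: 30 epoxyquinone
Product: 31 (1S,2S,5R,6S)-4-({[tert-butyl(diphenyl)silyl]oxy}methyl)-1-[(1S,2Z)-1-hydroxy-3-iodobut-2-en-1-yl]-7-oxabicyclo[4.1.0]hept-3-ene-2,5-diol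
Conditions: NaBH4, CeCl3·7H2O, MeOH, −78 °C
Reagents that add atoms: none
Why: Luche 1,2-reduction of both carbonyls; the C12 side chain lies on the face opposite the epoxide (α to C17, pseudoaxial 1,3 to C14), so hydride should enter syn to the epoxide oxygen at both carbons and give the cis-1,4-diol anti to the epoxide (C14 R, C17 S).

Step 17
Reactants: 31 epoxy triol
Product: 32 tris(triethylsilyl) ether of 31 at the C11, C14 and C17 oxygens (descriptors as in 31)
Conditions: Et3SiOTf, 2,6-lutidine, CH2Cl2, −78 → 0 °C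
Reagents that add atoms: triethylsilyl trifluoromethanesulfonate, CC[Si](CC)(CC)OS(=O)(=O)C(F)(F)F
Why: Buffered silyl triflate silylation of the three secondary alcohols at low temperature leaves the epoxide and the alkenyl iodide untouched.

Step 18
Reactants: 20 ring-A alkyne; 32 (Z)-iodide
Product: 35 fully silylated target (four triethylsilyl ethers at the C2, C11, C14 and C17 oxygens, tert-butyldiphenylsilyl ether at the primary oxygen), via alkenylzirconocene 33 (not isolated), via alkenylzinc chloride 34 (not isolated)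
Conditions: Cp2ZrHCl, THF, 25 °C; ZnCl2; then 32, Pd(PPh3)4 (5 mol %), 25 → 40 °C
Reagents that add atoms: none
Why: Syn, anti-Markovnikov hydrozirconation gives the (E)-alkenylzirconocene, and transmetalation to zinc followed by Negishi coupling on zerovalent palladium proceeds with retention at both alkenes, giving the (7E,9Z)-diene.

Step 19
Reactants: 35 fully silylated target
Product: 36 (1R,2S,5R,6S)-4-(hydroxymethyl)-1-{(1S,2Z,4E)-1-hydroxy-5-[(1S,5R)-5-hydroxy-2,6,6-trimethylcyclohex-2-en-1-yl]-3-methylpenta-2,4-dien-1-yl}-7-oxabicyclo[4.1.0]hept-3-ene-2,5-diol (CNP0389279.1)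
Conditions: Bu4NF, AcOH, THF, 0 → 25 °C
Reagents that add atoms: none
Why: Buffered fluoride cleaves the four triethylsilyl ethers and the primary tert-butyldiphenylsilyl ether, and the acetic acid buffer suppresses base-induced epoxide migration (Payne rearrangement).

**Compound list**

1 | isobutyryl chloride | CC(C)C(Cl)=O | starting material
2 | 1-ethoxyprop-1-yne | CC#COCC | starting material
3 | dimethylketene | CC(C)=C=O | intermediate
4 | 3-ethoxy-2,4,4-trimethylcyclobut-2-en-1-one | CCOC1=C(C)C(=O)C1(C)C | intermediate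
5 | ethynyl(trimethyl)silane | C#C[Si](C)(C)C | starting material
6 | lithium (trimethylsilyl)acetylide | [Li]C#C[Si](C)(C)C | intermediate
7 | 3-ethoxy-2,4,4-trimethyl-1-[(trimethylsilyl)ethynyl]cyclobut-2-en-1-ol (racemic) | CCOC1=C(C)C(O)(C#C[Si](C)(C)C)C1(C)C | intermediate
8 | 2,4,4-trimethyl-3-[(trimethylsilyl)ethynyl]cyclobut-2-en-1-one | CC1=C(C#C[Si](C)(C)C)C(C)(C)C1=O | intermediate
9 | 1,1-diethoxyethene | C=C(OCC)OCC | starting material
10 | 2,4-dimethyl-3-[(trimethylsilyl)ethynyl]penta-1,3-dien-1-one (vinylketene) | CC(C)=C(C#C[Si](C)(C)C)C(C)=C=O | intermediate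
11 | 3,3-diethoxy-2-methyl-2-[4-methyl-1-(trimethylsilyl)pent-3-en-1-yn-3-yl]cyclobutan-1-one (racemic) | CCOC1(OCC)CC(=O)C1(C)C(C#C[Si](C)(C)C)=C(C)C | intermediate
12 | 5,5-diethoxy-2,4,4-trimethyl-3-[(trimethylsilyl)ethynyl]cyclohex-2-en-1-one | CC1=C(C#C[Si](C)(C)C)C(C)(C)C(OCC)(OCC)CC1=O | intermediate
13 | (1S)-5,5-diethoxy-2,4,4-trimethyl-3-[(trimethylsilyl)ethynyl]cyclohex-2-en-1-ol | CC1=C(C#C[Si](C)(C)C)C(C)(C)C(OCC)(OCC)C[C@@H]1O | intermediate
14 | (5S)-5-hydroxy-2,2,4-trimethyl-3-[(trimethylsilyl)ethynyl]cyclohex-3-en-1-one | CC1=C(C#C[Si](C)(C)C)C(C)(C)C(=O)C[C@@H]1O | intermediate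
15 | (1R,3S)-4,6,6-trimethyl-5-[(trimethylsilyl)ethynyl]cyclohex-4-ene-1,3-diol (cis) | CC1=C(C#C[Si](C)(C)C)C(C)(C)[C@H](O)C[C@@H]1O | intermediate
16 | (1R,3S)-5-ethynyl-4,6,6-trimethylcyclohex-4-ene-1,3-diol (cis) | CC1=C(C#C)C(C)(C)[C@H](O)C[C@@H]1O | intermediate
17 | 1-[(1R,5R)-3-ethynyl-5-hydroxy-2,4,4-trimethylcyclohex-2-en-1-yl]-1-(2-nitrobenzenesulfonyl)hydrazine | CC1=C(C#C)C(C)(C)[C@H](O)C[C@H]1N(N)S(=O)(=O)c2ccccc2[N+](=O)[O-] | intermediate
18 | (1R,5R)-5-diazenyl-3-ethynyl-2,2,4-trimethylcyclohex-3-en-1-ol | CC1=C(C#C)C(C)(C)[C@H](O)C[C@H]1N=N | intermediate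
19 | (1R,5S)-5-ethynyl-4,6,6-trimethylcyclohex-3-en-1-ol | CC1=CC[C@@H](O)C(C)(C)[C@H]1C#C | intermediate
20 | triethyl{[(1R,5S)-5-ethynyl-4,6,6-trimethylcyclohex-3-en-1-yl]oxy}silane | CC1=CC[C@@H](O[Si](CC)(CC)CC)C(C)(C)[C@H]1C#C | intermediate
21 | 4-bromo-2,5-dimethoxybenzaldehyde | COc1cc(C=O)c(OC)cc1Br | starting material
22 | 4-(hydroxymethyl)-2,5-dimethoxybenzaldehyde | COc1cc(C=O)c(OC)cc1CO | intermediate
23 | 4-({[tert-butyl(diphenyl)silyl]oxy}methyl)-2,5-dimethoxybenzaldehyde | COc1cc(C=O)c(OC)cc1CO[Si](c2ccccc2)(c2ccccc2)C(C)(C)C | intermediate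
24 | 1-[4-({[tert-butyl(diphenyl)silyl]oxy}methyl)-2,5-dimethoxyphenyl]but-2-yn-1-ol (racemic) | CC#CC(O)c1cc(OC)c(CO[Si](c2ccccc2)(c2ccccc2)C(C)(C)C)cc1OC | intermediate
25 | 1-[4-({[tert-butyl(diphenyl)silyl]oxy}methyl)-2,5-dimethoxyphenyl]but-2-yn-1-one | CC#CC(=O)c1cc(OC)c(CO[Si](c2ccccc2)(c2ccccc2)C(C)(C)C)cc1OC | intermediate
26 | (1S)-1-[4-({[tert-butyl(diphenyl)silyl]oxy}methyl)-2,5-dimethoxyphenyl]but-2-yn-1-ol | CC#C[C@H](O)c1cc(OC)c(CO[Si](c2ccccc2)(c2ccccc2)C(C)(C)C)cc1OC | intermediate
27 | sodium cyclic (Z)-alkenylalanate of 26 (five-membered C–C=C–Al–O ring, two 2-methoxyethoxy groups on aluminium) | CC1=C[C@@H](c2cc(OC)c(CO[Si](c3ccccc3)(c3ccccc3)C(C)(C)C)cc2OC)O[Al-]1(OCCOC)OCCOC.[Na+] | intermediate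
28 | (1S,2Z)-1-[4-({[tert-butyl(diphenyl)silyl]oxy}methyl)-2,5-dimethoxyphenyl]-3-iodobut-2-en-1-ol | I/C(C)=C\[C@H](O)c1cc(OC)c(CO[Si](c2ccccc2)(c2ccccc2)C(C)(C)C)cc1OC | intermediate
29 | 2-({[tert-butyl(diphenyl)silyl]oxy}methyl)-5-[(1S,2Z)-1-hydroxy-3-iodobut-2-en-1-yl]cyclohexa-2,5-diene-1,4-dione | I/C(C)=C\[C@H](O)C1=CC(=O)C(CO[Si](c2ccccc2)(c2ccccc2)C(C)(C)C)=CC1=O | intermediate
30 | (1S,6R)-4-({[tert-butyl(diphenyl)silyl]oxy}methyl)-1-[(1S,2Z)-1-hydroxy-3-iodobut-2-en-1-yl]-7-oxabicyclo[4.1.0]hept-3-ene-2,5-dione | I/C(C)=C\[C@H](O)[C@]12O[C@H]1C(=O)C(CO[Si](c3ccccc3)(c3ccccc3)C(C)(C)C)=CC2=O | intermediate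
31 | (1S,2S,5R,6S)-4-({[tert-butyl(diphenyl)silyl]oxy}methyl)-1-[(1S,2Z)-1-hydroxy-3-iodobut-2-en-1-yl]-7-oxabicyclo[4.1.0]hept-3-ene-2,5-diol (both ring hydroxyls trans to the epoxide) | I/C(C)=C\[C@H](O)[C@]12O[C@H]1[C@H](O)C(CO[Si](c3ccccc3)(c3ccccc3)C(C)(C)C)=C[C@@H]2O | intermediate
32 | tris(triethylsilyl) ether of 31 (C11, C14 and C17 oxygens; descriptors as in 31) | I/C(C)=C\[C@H](O[Si](CC)(CC)CC)[C@]12O[C@H]1[C@H](O[Si](CC)(CC)CC)C(CO[Si](c3ccccc3)(c3ccccc3)C(C)(C)C)=C[C@@H]2O[Si](CC)(CC)CC | intermediate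
33 | chlorobis(cyclopentadienyl)[(E)-2-{(1S,5R)-2,6,6-trimethyl-5-[(triethylsilyl)oxy]cyclohex-2-en-1-yl}ethenyl]zirconium | CC1=CC[C@@H](O[Si](CC)(CC)CC)C(C)(C)[C@H]1/C=C/[Zr](Cl)(C2C=CC=C2)C2C=CC=C2 | intermediate
34 | chloro[(E)-2-{(1S,5R)-2,6,6-trimethyl-5-[(triethylsilyl)oxy]cyclohex-2-en-1-yl}ethenyl]zinc | CC1=CC[C@@H](O[Si](CC)(CC)CC)C(C)(C)[C@H]1/C=C/[Zn]Cl | intermediate
35 | fully silylated 36 (triethylsilyl ethers at the C2, C11, C14 and C17 oxygens, tert-butyldiphenylsilyl ether at the primary oxygen; (7E,9Z)) | CC1=CC[C@@H](O[Si](CC)(CC)CC)C(C)(C)[C@H]1/C=C/C(C)=C\[C@H](O[Si](CC)(CC)CC)[C@]12O[C@H]1[C@H](O[Si](CC)(CC)CC)C(CO[Si](c3ccccc3)(c3ccccc3)C(C)(C)C)=C[C@@H]2O[Si](CC)(CC)CC | intermediate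
36 | (1R,2S,5R,6S)-4-(hydroxymethyl)-1-{(1S,2Z,4E)-1-hydroxy-5-[(1S,5R)-5-hydroxy-2,6,6-trimethylcyclohex-2-en-1-yl]-3-methylpenta-2,4-dien-1-yl}-7-oxabicyclo[4.1.0]hept-3-ene-2,5-diol | CC1=CC[C@@H](O)C(C)(C)[C@H]1/C=C/C(C)=C\[C@H](O)[C@]12O[C@H]1[C@H](O)C(CO)=C[C@@H]2O | target

**Step count and risks**

Total step count: 19 (ring-A fragment steps 1–7, ring-B fragment steps 8–17, union step 18, deprotection step 19).
Longest linear sequence: 12 steps (steps 8–19, from 21).

Steps most likely to fail:

1. Step 3 (key step). The zwitterion may collapse only at the α-carbon and stay as the four-membered ring, or transfer a proton to give an open-chain acyl ketene acetal. The vinylketene may also undergo 1,5-hydrogen shift faster than it is trapped, or the β-keto ketal may lose ethanol.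
   Fallback (known chemistry, sets out from 5, comes back at 15): commercial 4,4-dimethylcyclohexane-1,3-dione is C-methylated (MeI, K2CO3) to 2,4,4-trimethylcyclohexane-1,3-dione F1 and converted (EtOH, TsOH) at its less hindered carbonyl into 3-ethoxy-2,6,6-trimethylcyclohex-2-en-1-one F2. The lithium acetylide of 5 (with CeCl3) adds to the remaining carbonyl and acid hydrolysis (Stork–Danheiser transposition) gives 2,4,4-trimethyl-3-[(trimethylsilyl)ethynyl]cyclohex-2-en-1-one F3. IBX dehydrogenation gives the cross-conjugated 2,4,4-trimethyl-3-[(trimethylsilyl)ethynyl]cyclohexa-2,5-dien-1-one F4. Amine-salt-catalysed asymmetric Weitz–Scheffer epoxidation (H2O2, cinchona-derived primary amine) of the less substituted enone double bond gives the epoxy enone F5. Reductive opening at the α-carbon (PhSeNa from (PhSe)2 and NaBH4, AcOH) gives the (5R)-5-hydroxy enone F6. Luche reduction, with axial attack on the 5-substituted cyclohexenone, should give cis-diol 15, which is desilylated to 16 as in step 5.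

2. Step 15. The peroxide may be delivered to the other quinone double bond or to the other face, and the base may trigger redox isomerisation of the hydroxyalkyl quinone.
   Fallback (sets out from 29, comes back at 30, no new compound): stereocontrol is taken from a chiral reagent instead of from C11 alone. This is a tartrate-mediated, hydroxyl-directed nucleophilic epoxidation (Ph3COOH, NaN(SiMe3)2, diisopropyl tartrate, PhMe, −50 °C), in which a sodium tartrate–peroxide aggregate bound to the C11 alkoxide selects both the double bond and the face. The tartrate antipode is chosen to match C11.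

3. Step 16. Hydride may attack C14 anti to the epoxide oxygen, which is the intrinsic preference of α,β-epoxy ketones, giving the wrong carbinol configuration there.
   Fallback (sets out from 30, comes back at 31): the reduction is accepted as giving the C14-epimeric triol F7. Mitsunobu esterification (4-nitrobenzoic acid, PPh3, DIAD) at C14, the least hindered of the three allylic hydroxyls (C11 and C17 both flank the quaternary C12), inverts that center to give the 4-nitrobenzoate F8. Methanolysis (K2CO3, MeOH, 0 °C) then gives 31.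

**Further compounds**

F1 | step 3 | 2,4,4-trimethylcyclohexane-1,3-dione | CC1C(=O)CCC(C)(C)C1=O
F2 | step 3 | 3-ethoxy-2,6,6-trimethylcyclohex-2-en-1-one | CCOC1=C(C)C(=O)C(C)(C)CC1
F3 | step 3 | 2,4,4-trimethyl-3-[(trimethylsilyl)ethynyl]cyclohex-2-en-1-one | CC1=C(C#C[Si](C)(C)C)C(C)(C)CCC1=O
F4 | step 3 | 2,4,4-trimethyl-3-[(trimethylsilyl)ethynyl]cyclohexa-2,5-dien-1-one | CC1=C(C#C[Si](C)(C)C)C(C)(C)C=CC1=O
F5 | step 3 | (1S,6S)-3,5,5-trimethyl-4-[(trimethylsilyl)ethynyl]-7-oxabicyclo[4.1.0]hept-3-en-2-one | CC1=C(C#C[Si](C)(C)C)C(C)(C)[C@@H]2O[C@@H]2C1=O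
F6 | step 3 | (5R)-5-hydroxy-2,4,4-trimethyl-3-[(trimethylsilyl)ethynyl]cyclohex-2-en-1-one | CC1=C(C#C[Si](C)(C)C)C(C)(C)[C@H](O)CC1=O
F0 | step 15 | none | none
F7 | step 16 | (1S,2S,5S,6S)-4-({[tert-butyl(diphenyl)silyl]oxy}methyl)-1-[(1S,2Z)-1-hydroxy-3-iodobut-2-en-1-yl]-7-oxabicyclo[4.1.0]hept-3-ene-2,5-diol (C14 epimer of 31) | I/C(C)=C\[C@H](O)[C@]12O[C@H]1[C@@H](O)C(CO[Si](c3ccccc3)(c3ccccc3)C(C)(C)C)=C[C@@H]2O
F8 | step 16 | C14 4-nitrobenzoate of 31 (configuration of 31 at C14) | I/C(C)=C\[C@H](O)[C@]12O[C@H]1[C@H](OC(=O)c3ccc(cc3)[N+](=O)[O-])C(CO[Si](c4ccccc4)(c4ccccc4)C(C)(C)C)=C[C@@H]2O
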